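## Analysis of the target

Compound 31 is a bisabolane-type sesquiterpenoid triester built on a cyclohexane numbered here C1–C6. C1 carries the side chain, C2 is the only methylene, C3 and C4 are bridged by an oxirane oxygen (a 7-oxabicyclo[4.1.0]heptane), C4 also bears a methyl group, and C5 and C6 bear angelate [(Z)-2-methylbut-2-enoate] esters. The chain is C7(=C14H2)–C8H(OAc)–C9H2–C10H=C11(CH3)2, so C7 is a 1,1-disubstituted alkene carbon and C8 an allylic acetate. The ring holds five contiguous stereocentres (1S,3S,4S,5S,6R) and the chain one more (8S); the C1 chain, O6 and the oxirane oxygen lie on one face of the ring, O5 and the C4 methyl on the other. The angelates isomerise to tiglates under nucleophilic, basic or hot conditions, the trisubstituted oxirane is open to acid and to Payne-type migration once O5 is free, and the C8 acetate is allylic. The difficulty lies in the dense oxygen array C3–C6 around the fully substituted carbon C4, and in C8, which is separated from the ring by the sp2 carbon C7. The strategy rests on C4: a quaternary oxygen-bearing carbon flanked by oxygenated C3 and C5. With C5 at the ketone level this is a tertiary acyloin, whose C4–C5 bond can be made by umpolung of a C5 aldehyde onto a C4 methyl ketone, so the ring problem reduces to an open chain that holds only C1, C3 and C6.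

## Retrosynthetic reasoning

**Ester C–O bonds at O5 and O6 (31 ⇒ 28 + 29).** The angelates are the most fragile groups, so they go on last and together, from diol 28 and angelic acid 29. The acetate on O8 is placed one stage earlier (27 from 26), while O5 and O6 are still silylated, because that is the only point at which O8 differs from the other two hydroxyls.

**C7–C8 (26 ⇒ 23 + 25).** This cut separates the ring from the prenyl-bearing aldehyde 25 (one oxidation from alcohol 24). It creates the C8 carbinol and leaves the C7=C14 methylene in place in the same step. The forward coupling of alkenyl triflate 23 with an enolisable β,γ-unsaturated aldehyde must spare the oxirane and set 8S by reagent control.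

**C7–C14 and the triflate (23 ⇒ 22 ⇒ 21).** The triflate comes from methyl ketone 22, whose methyl carbon C14 is added to the C7 Weinreb amide of 21. Carrying C7 as this amide from the aldol stage onwards avoids any redox adjustment of the carboxyl carbon and keeps the C1 α-hydrogen weakly acidic throughout.

**Oxirane C3–O bond (21 ⇒ 20 ⇒ 19 ⇒ 18 ⇒ 17).** The oxirane is closed by O4 displacing a C3 mesylate with inversion, not by epoxidising a C3=C4 alkene, whose face cis to the C1 substituent could not be guaranteed. This requires the C3 oxygen to be carried trans to O4, that is, with the configuration opposite to the one it has in 31. A TES ether on O3 against TBS ethers on O5 and O6 gives the one differentiation that is needed.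

**C5–H (17 ⇒ 16).** The ketone left by the acyloin closure is reduced with hydride delivered from the neighbouring tertiary hydroxyl, which puts O5 trans to O4 and O6.

**C4–C5 (16 ⇒ 15), the key disconnection.** This is the only ring bond whose formation both closes the ring and creates the quaternary carbinol. It leaves a chain (15) whose three stereocentres C1, C3 and C6 are all of types that standard acyclic methods deliver. The forward reaction must use the aldehyde as the acyl-anion donor and the ketone as acceptor, choose one face of the ketone, and leave the α-silyloxy aldehyde centre C6 intact.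

**Two C=O from two C=C (15 ⇒ 14).** Both carbonyl groups are unveiled at once by ozonolysis of diene 14, so the sensitive keto-aldehyde exists only immediately before the key step and the aldol step never sees a ketone.

**C1–C6 (14 ⇒ 13 ⇒ 12 ⇒ 10 + 11).** C1 and C6 have the syn-aldol relationship, so they are set together by an auxiliary-controlled aldol reaction of imide 10 with acrolein 11, whose vinyl group is the latent C5 aldehyde. The auxiliary is exchanged directly for the Weinreb amide (13) and O6 is silylated (14).

**Chiral pool for C3 (10 ⇒ 7 + 8; 7 ⇒ 4 ⇒ 3 ⇒ 1).** Lactone acid 1 supplies C3 with the required (inverted) oxygen configuration. Its carboxyl carbon becomes C4 (methyl ketone 3, masked as the isopropenyl group of 4), and its lactone carbonyl becomes C7 after ring opening to acid 7 and attachment of auxiliary 8.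

## Alternatives that were turned down

**Alternative 1:** The ring bond C2–C3 is cut, with C1 as a ketone. In the forward sense, Hg(OCOCF3)2-catalysed hydration of the exocyclic enol ether of the 2-C-methyl pyranoside A2 opens the acetal, and the mercury enolate centred on C2 adds to the liberated C3 aldehyde carbon (Ferrier carbocyclisation) to give β-hydroxy ketone A1.
- For: the closure is a dependable reaction, and the O5/O6 trans pair and the quaternary C4 carbinol are already in the sugar. No facial question arises at C4 in the key step; on that point it is stronger than the chosen route.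
- Against: C1 emerges as a ketone, so the stereocentre that carries the whole side chain still has to be created on the ring, next to a β-hydroxyl that eliminates easily. In A1 the C3 hydroxyl is cis to the C4 hydroxyl, so O4 cannot close the oxirane until C3 has been inverted. A2 itself requires a branched-sugar synthesis (C-methyl addition to a 2-ulose with its own facial issue, selective protection, formation of the 5-ene), and the PMB ethers must later be exchanged.
- Comparison: it is longer and leaves the two hardest relationships (C1 and the oxirane face) open. The chosen route fixes C1 with its carbon substituent in the aldol step and delivers C3 already set for displacement.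

**Alternative 2:** The C4–O bond and a C3–halogen bond are cut across a C3=C4 alkene, with the C7 carboxyl as tether. In the forward sense, iodolactonisation of cyclohexene acid A4 gives the bridged δ-lactone A3; lactone opening would then let O4 displace the anti iodide and close the oxirane.
- For: the tether forces O4 onto the face of C7, so the oxirane face and the quaternary centre are set with certainty. This is a stronger answer to the C4 question than catalyst control.
- Against: A4 must already carry C1, C5 and C6, and its oxygenation pattern does not correspond to a normal-demand Diels–Alder adduct, so its enantioselective preparation would dominate the synthesis. The carboxylate can also reach C3 to give the bridged γ-lactone, so the regiochemistry rests on Markovnikov polarisation alone. The iodonium ion has to form on the face that carries the C5 silyloxy group.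
- Comparison: what the chosen strategy offers in its place is a ring built catalytically from a chain whose stereocentres come from the chiral pool and one aldol reaction, with no need for a pre-formed stereodefined cyclohexene.

**Alternative 3:** The ring bond C1–C6 is cut. In the forward sense, zinc or CrCl2 converts the 2-(bromomethyl)enoate A6 into an allylmetal whose γ-carbon C1 adds to the C6 aldehyde; the resulting alkoxide lactonises onto C8 to give the cis-fused α-methylene lactone A5.
- For: one step forms the ring, the C7=C14 methylene and the cis C1/C6 relationship, with C8 already at the carboxyl level. For the C7/C14/C8 unit this is more economical than the amide → ketone → triflate → coupling sequence used here.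
- Against: A6 must already contain the trisubstituted oxirane next to an α-alkoxy aldehyde, a combination exposed to the Lewis-acidic metal halides of the key step. The C5/C6 trans relationship depends on Felkin versus chelation control at that aldehyde. Converting the lactone carbonyl of A5 into the C8 carbinol means organometallic addition to a Michael acceptor followed by a ketone reduction, so C8 is not solved either.
- Comparison: the chosen route forms the oxirane after the ring, by a stereospecific displacement, and closes the ring under near-neutral catalytic conditions.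

Key step: step 9

Remark on the chemistry: the sense of induction of the carbene catalyst (step 9) and of the chromium ligand (step 17) is assigned from the accepted transition-state models; in both cases the mirror-image catalyst is available and would be used if the pairing with the substrate proves mismatched.

## Route

Step 1
Reactants: 1 (2R)-5-oxooxolane-2-carboxylic acid
Product: 3 (5R)-5-acetyloxolan-2-one, via acid chloride 2 (not isolated)
Conditions: (COCl)2, cat. DMF, CH2Cl2, 0 °C → rt; evaporate; Me2CuLi, Et2O, −78 °C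
Reagents that add atoms: oxalyl chloride, O=C(Cl)C(=O)Cl (chlorine of 2 only); lithium dimethylcuprate, [Li+].C[Cu-]C
Why: Acid chloride formation followed by acylation of a Gilman cuprate stops at the ketone. The lactone carbonyl is inert to the cuprate at −78 °C and the stereocentre (future C3) is not enolised.

Step 2
Reactants: 3 (5R)-5-acetyloxolan-2-one
Product: 4 (5R)-5-(prop-1-en-2-yl)oxolan-2-one
Conditions: Zn, CH2Br2, TiCl4, THF/CH2Cl2, 0 °C → rt
Reagents that add atoms: dibromomethane, BrCBr
Why: Lombardo methylenation converts the ketone into the 1,1-disubstituted alkene that masks the C4 ketone. The reagent is non-basic, so the α-acyloxy stereocentre should not epimerise, and it does not methylenate the lactone.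

Step 3
Reactants: 4 (5R)-5-(prop-1-en-2-yl)oxolan-2-one
Product: 7 (4R)-5-methyl-4-(triethylsilyloxy)hex-5-enoic acid, via potassium hydroxy carboxylate 5 (not isolated), via bis-silylated hydroxy acid 6 (not isolated)
Conditions: KOH, THF/H2O, rt; evaporate; TESCl, imidazole, DMF, 0 °C → rt; then aq. THF, rt; citric acid to pH 5
Reagents that add atoms: potassium hydroxide, [K+].[OH-]; chlorotriethylsilane, CC[Si](Cl)(CC)CC
Why: Saponification cleaves the acyl C–O bond, so the C3–O bond and its configuration are retained. Silylation of the dry salt caps the alcohol before it can relactonise, and the labile silyl ester is then hydrolysed in wet THF while the secondary TES ether stays.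

Step 4
Reactants: 7 (4R)-5-methyl-4-(triethylsilyloxy)hex-5-enoic acid; 8 (4R)-4-benzyl-1,3-oxazolidin-2-one
Product: 10 (4R)-4-benzyl-3-[(4R)-5-methyl-4-(triethylsilyloxy)hex-5-enoyl]-1,3-oxazolidin-2-one, via mixed pivalic anhydride 9 (not isolated)
Conditions: PivCl, Et3N, THF, −20 °C; then 8, LiCl, −20 °C → rt
Reagents that add atoms: pivaloyl chloride, CC(C)(C)C(=O)Cl (acyl group of 9 only)
Why: Mixed-anhydride N-acylation of the oxazolidinone under mild conditions that do not touch the TES ether; no stereocentre is formed.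

Step 5
Reactants: 10 (4R)-4-benzyl-3-[(4R)-5-methyl-4-(triethylsilyloxy)hex-5-enoyl]-1,3-oxazolidin-2-one; 11 acrolein (prop-2-enal)
Product: 12 (4R)-4-benzyl-3-[(2R,4R)-2-[(1S)-1-hydroxyprop-2-en-1-yl]-5-methyl-4-(triethylsilyloxy)hex-5-enoyl]-1,3-oxazolidin-2-one
Conditions: Bu2BOTf, iPr2NEt, CH2Cl2, −78 → 0 °C; 11, −78 → 0 °C; pH 7 buffer, MeOH, H2O2, 0 °C
Reagents that add atoms: none
Why: Evans syn-aldol reaction: the dibutylboron (Z)-enolate reacts through a closed chair transition state on the enolate face opposite the benzyl group of the (R)-auxiliary, which sets C1 (R) and the carbinol carbon C6 (S) in the required syn relationship. Acrolein reacts 1,2 and its vinyl group is the latent C5 aldehyde; the remote C3 centre is overridden by the auxiliary.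

Step 6
Reactants: 12 (4R)-4-benzyl-3-[(2R,4R)-2-[(1S)-1-hydroxyprop-2-en-1-yl]-5-methyl-4-(triethylsilyloxy)hex-5-enoyl]-1,3-oxazolidin-2-one
Product: 13 (2R,4R)-2-[(1S)-1-hydroxyprop-2-en-1-yl]-N-methoxy-N,5-dimethyl-4-(triethylsilyloxy)hex-5-enamide
Conditions: MeNHOMe·HCl, AlMe3, CH2Cl2, −20 → 0 °C
Reagents that add atoms: N,O-dimethylhydroxylamine hydrochloride, CNOC.Cl
Why: Aluminium amide transamination of a β-hydroxy imide, assisted by the free C6 hydroxyl as its aluminium alkoxide, gives the Weinreb amide directly and releases the auxiliary without retro-aldol cleavage or epimerisation at C1.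

Step 7
Reactants: 13 (2R,4R)-2-[(1S)-1-hydroxyprop-2-en-1-yl]-N-methoxy-N,5-dimethyl-4-(triethylsilyloxy)hex-5-enamide
Product: 14 (2R,4R)-2-[(1S)-1-(tert-butyldimethylsilyloxy)prop-2-en-1-yl]-N-methoxy-N,5-dimethyl-4-(triethylsilyloxy)hex-5-enamide
Conditions: TBSOTf, 2,6-lutidine, CH2Cl2, −78 → 0 °C
Reagents that add atoms: tert-butyldimethylsilyl triflate, CC(C)(C)[Si](C)(C)OS(=O)(=O)C(F)(F)F
Why: Silyl triflate silylation of the allylic secondary alcohol; the TBS ether is chosen to outlast the later selective removal of the C3 TES ether.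

Step 8
Reactants: 14 (2R,4R)-2-[(1S)-1-(tert-butyldimethylsilyloxy)prop-2-en-1-yl]-N-methoxy-N,5-dimethyl-4-(triethylsilyloxy)hex-5-enamide
Product: 15 (2R,4R)-2-[(1R)-1-(tert-butyldimethylsilyloxy)-2-oxoethyl]-N-methoxy-N-methyl-5-oxo-4-(triethylsilyloxy)hexanamide
Conditions: O3, CH2Cl2, −78 °C; then PPh3, −78 °C → rt
Reagents that add atoms: ozone, [O-][O+]=O
Why: Ozonolysis with reductive work-up cleaves the vinyl group to the C5 aldehyde and the isopropenyl group to the C4 methyl ketone in one neutral operation, so neither silyl ether nor the α-centres C3 and C6 are put at risk. Compound 15 is used without storage.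

Step 9
Reactants: 15 (2R,4R)-2-[(1R)-1-(tert-butyldimethylsilyloxy)-2-oxoethyl]-N-methoxy-N-methyl-5-oxo-4-(triethylsilyloxy)hexanamide
Product: 16 (1R,2R,4S,5R)-2-(tert-butyldimethylsilyloxy)-4-hydroxy-N-methoxy-N,4-dimethyl-3-oxo-5-(triethylsilyloxy)cyclohexane-1-carboxamide
Conditions: (5aS,10bR)-2-(pentafluorophenyl)-5a,10b-dihydro-4H,6H-indeno[2,1-b][1,2,4]triazolo[4,3-d][1,4]oxazin-2-ium tetrafluoroborate (15 mol%), Et3N (15 mol%), toluene (0.02 M), rt
Reagents that add atoms: none
Why: The carbene released from the triazolium salt adds to the only aldehyde (C5); proton transfer gives the enaminol (Breslow intermediate), whose nucleophilic C5 attacks the C4 methyl ketone, and collapse of the adduct releases the carbene and leaves the tertiary α-ketol. This is the carbene-catalysed intramolecular crossed aldehyde–ketone benzoin reaction, known for keto-aldehydes that close six-membered rings and for α-oxygenated aldehydes. The ring closes in a 6-exo-trig mode, C5 adding to the ketone carbon C4 with the C4=O bond outside the forming ring. The one new stereocentre, C4, is set by the ketone face that is attacked. In the chair-like transition state that keeps the C3 and C6 silyloxy groups equatorial, the ketone oxygen lies equatorial and gauche to the enaminol hydroxyl (hydrogen bond) and the methyl axial, which places O4 trans to O3 and cis to O6 and the C1 carboxamide (4S); the catalyst antipode is chosen to reinforce this preference. Chemoselectivity follows from the fact that only an aldehyde can form the Breslow intermediate, the ketone acting as acceptor only; dilution suppresses intermolecular aldehyde–aldehyde coupling, and silyloxide is too poor a leaving group for redox elimination from the α-silyloxy aldehyde. The acidic pentafluorophenyl triazolium needs only a weak amine base, which should keep C6 (α to the aldehyde) and C1 from epimerising and prevent β-elimination of the C6 silyloxy group.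

Step 10
Reactants: 16 (1R,2R,4S,5R)-2-(tert-butyldimethylsilyloxy)-4-hydroxy-N-methoxy-N,4-dimethyl-3-oxo-5-(triethylsilyloxy)cyclohexane-1-carboxamide
Product: 17 (1R,2R,3S,4R,5R)-2-(tert-butyldimethylsilyloxy)-3,4-dihydroxy-N-methoxy-N,4-dimethyl-5-(triethylsilyloxy)cyclohexane-1-carboxamide
Conditions: Me4NBH(OAc)3, MeCN/AcOH, −30 °C
Reagents that add atoms: none
Why: Hydroxyl-directed reduction: the tertiary C4 hydroxyl exchanges an acetate on boron and delivers hydride intramolecularly to the face of the C5 carbonyl on which it sits, so the new C5 hydroxyl should appear on the opposite face, trans to O4 and to O6. Amide and silyl ethers are inert to the triacetoxyborohydride.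

Step 11
Reactants: 17 (1R,2R,3S,4R,5R)-2-(tert-butyldimethylsilyloxy)-3,4-dihydroxy-N-methoxy-N,4-dimethyl-5-(triethylsilyloxy)cyclohexane-1-carboxamide
Product: 18 (1R,2R,3S,4S,5R)-2,3-bis(tert-butyldimethylsilyloxy)-4-hydroxy-N-methoxy-N,4-dimethyl-5-(triethylsilyloxy)cyclohexane-1-carboxamide
Conditions: TBSOTf, 2,6-lutidine, CH2Cl2, −78 °C
Reagents that add atoms: tert-butyldimethylsilyl triflate, CC(C)(C)[Si](C)(C)OS(=O)(=O)C(F)(F)F
Why: Silylation at low temperature discriminates the secondary C5 hydroxyl from the tertiary C4 hydroxyl, which must stay free as the later oxirane oxygen.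

Step 12
Reactants: 18 (1R,2R,3S,4S,5R)-2,3-bis(tert-butyldimethylsilyloxy)-4-hydroxy-N-methoxy-N,4-dimethyl-5-(triethylsilyloxy)cyclohexane-1-carboxamide
Product: 19 (1R,2R,3S,4S,5R)-2,3-bis(tert-butyldimethylsilyloxy)-4,5-dihydroxy-N-methoxy-N,4-dimethylcyclohexane-1-carboxamide
Conditions: PPTS, MeOH/CH2Cl2, 0 °C
Reagents that add atoms: none
Why: Acid-catalysed methanolysis removes a secondary TES ether far faster than secondary TBS ethers, so only the C3 hydroxyl is freed.

Step 13
Reactants: 19 (1R,2R,3S,4S,5R)-2,3-bis(tert-butyldimethylsilyloxy)-4,5-dihydroxy-N-methoxy-N,4-dimethylcyclohexane-1-carboxamide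
Product: 21 (1S,3R,4R,5S,6S)-4,5-bis(tert-butyldimethylsilyloxy)-N-methoxy-N,6-dimethyl-7-oxabicyclo[4.1.0]heptane-3-carboxamide, via C3 mesylate 20 (not isolated)
Conditions: MsCl, Et3N, CH2Cl2, 0 °C; then MeOH, K2CO3, rt
Reagents that add atoms: methanesulfonyl chloride, CS(=O)(=O)Cl (sulfonyl group of 20 only)
Why: Sulfonylation takes the secondary C3 hydroxyl and not the tertiary C4 hydroxyl. Under carbonate in methanol the C4 alkoxide displaces the mesylate from the rear (3-exo-tet Williamson closure through the trans-diaxial conformer), which inverts C3 and places the oxirane on the face of O6 and the C1 substituent. The Weinreb amide does not acylate the cis C4 alkoxide.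

Step 14
Reactants: 21 (1S,3R,4R,5S,6S)-4,5-bis(tert-butyldimethylsilyloxy)-N-methoxy-N,6-dimethyl-7-oxabicyclo[4.1.0]heptane-3-carboxamide
Product: 22 1-[(1S,3R,4R,5S,6S)-4,5-bis(tert-butyldimethylsilyloxy)-6-methyl-7-oxabicyclo[4.1.0]heptan-3-yl]ethan-1-one
Conditions: MeMgBr, THF, −20 → 0 °C
Reagents that add atoms: methylmagnesium bromide, C[Mg]Br
Why: Grignard addition to the Weinreb amide stops at the chelated tetrahedral adduct, so only the methyl ketone is released on work-up. The hindered trisubstituted oxirane should not react with the Grignard reagent at or below 0 °C.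

Step 15
Reactants: 22 1-[(1S,3R,4R,5S,6S)-4,5-bis(tert-butyldimethylsilyloxy)-6-methyl-7-oxabicyclo[4.1.0]heptan-3-yl]ethan-1-one
Product: 23 1-[(1S,3R,4R,5S,6S)-4,5-bis(tert-butyldimethylsilyloxy)-6-methyl-7-oxabicyclo[4.1.0]heptan-3-yl]ethenyl trifluoromethanesulfonate
Conditions: KN(SiMe3)2, THF, −78 °C; then PhNTf2, −78 → 0 °C
Reagents that add atoms: N-phenylbis(trifluoromethanesulfonimide), O=S(=O)(N(c1ccccc1)S(=O)(=O)C(F)(F)F)C(F)(F)F
Why: Kinetic deprotonation with the hindered amide base takes the methyl group, not the C1 methine, and O-triflation of the terminal enolate gives the 1,1-disubstituted alkenyl triflate. Avoiding the C1 enolate also avoids β-elimination of the C6 silyloxy group.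

Step 16
Reactants: 24 4-methylpent-3-en-1-ol
Product: 25 4-methylpent-3-enal
Conditions: Dess–Martin periodinane, NaHCO3, CH2Cl2, 0 °C → rt; used at once as a solution
Reagents that add atoms: none
Why: Dess–Martin oxidation under bicarbonate buffering should give the β,γ-unsaturated aldehyde without migration of the double bond into conjugation.

Step 17
Reactants: 23 1-[(1S,3R,4R,5S,6S)-4,5-bis(tert-butyldimethylsilyloxy)-6-methyl-7-oxabicyclo[4.1.0]heptan-3-yl]ethenyl trifluoromethanesulfonate; 25 4-methylpent-3-enal
Product: 26 (3S)-2-[(1S,3S,4R,5S,6S)-4,5-bis(tert-butyldimethylsilyloxy)-6-methyl-7-oxabicyclo[4.1.0]heptan-3-yl]-6-methylhepta-1,5-dien-3-ol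
Conditions: CrCl2, NiCl2 (cat.), (R)-N-[2-(4-isopropyl-4,5-dihydro-1,3-oxazol-2-yl)-6-methylphenyl]methanesulfonamide, Et3N, THF/MeCN, rt
Reagents that add atoms: none
Why: Nozaki–Hiyama–Kishi coupling: nickel inserts into the alkenyl C–OTf bond, and transmetalation gives an alkenylchromium species that adds only to the aldehyde and tolerates oxirane and silyl ethers, forming C7–C8 with the C7=C14 methylene in place. The C8 configuration (S, addition to the Re face of the aldehyde) is assigned to the chiral sulfonamide ligand on chromium, because the bias from C1 cannot be predicted.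

Step 18
Reactants: 26 (3S)-2-[(1S,3S,4R,5S,6S)-4,5-bis(tert-butyldimethylsilyloxy)-6-methyl-7-oxabicyclo[4.1.0]heptan-3-yl]-6-methylhepta-1,5-dien-3-ol
Product: 27 (3S)-2-[(1S,3S,4R,5S,6S)-4,5-bis(tert-butyldimethylsilyloxy)-6-methyl-7-oxabicyclo[4.1.0]heptan-3-yl]-6-methylhepta-1,5-dien-3-yl acetate
Conditions: Ac2O, pyridine, DMAP (cat.), CH2Cl2, 0 °C → rt
Reagents that add atoms: acetic anhydride, CC(=O)OC(C)=O
Why: Standard acylation of the only free hydroxyl; no stereocentre is affected.

Step 19
Reactants: 27 (3S)-2-[(1S,3S,4R,5S,6S)-4,5-bis(tert-butyldimethylsilyloxy)-6-methyl-7-oxabicyclo[4.1.0]heptan-3-yl]-6-methylhepta-1,5-dien-3-yl acetate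
Product: 28 (3S)-2-[(1S,3S,4R,5S,6R)-4,5-dihydroxy-6-methyl-7-oxabicyclo[4.1.0]heptan-3-yl]-6-methylhepta-1,5-dien-3-yl acetate
Conditions: HF·pyridine, pyridine, THF, 0 °C → rt
Reagents that add atoms: none
Why: Buffered HF·pyridine cleaves both secondary TBS ethers without the basicity that would move the acetate or trigger Payne migration. The oxirane should survive because a cation at C4 is disfavoured by the adjacent C5 oxygen.

Step 20
Reactants: 28 (3S)-2-[(1S,3S,4R,5S,6R)-4,5-dihydroxy-6-methyl-7-oxabicyclo[4.1.0]heptan-3-yl]-6-methylhepta-1,5-dien-3-yl acetate; 29 angelic acid [(2Z)-2-methylbut-2-enoic acid]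
Product: 31 (1S,2S,3R,4S,6S)-4-[(3S)-3-acetoxy-6-methylhepta-1,5-dien-2-yl]-1-methyl-7-oxabicyclo[4.1.0]heptane-2,3-diyl bis[(2Z)-2-methylbut-2-enoate], via mixed angelic anhydride 30 (not isolated)
Conditions: 29, 2,4,6-trichlorobenzoyl chloride, Et3N, toluene, rt; then 28, 80 °C
Reagents that add atoms: 2,4,6-trichlorobenzoyl chloride, O=C(Cl)c1c(Cl)cc(Cl)cc1Cl (aroyl group of 30 only)
Why: Yamaguchi-type esterification with the preformed mixed anhydride acylates both hindered secondary hydroxyls. Leaving out nucleophilic catalysts and strong base should preserve the (Z)-geometry, since isomerisation to the tiglate runs through conjugate addition–elimination.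

## Compound list

1 | (2R)-5-oxooxolane-2-carboxylic acid | OC(=O)[C@H]1CCC(=O)O1 | starting material
2 | (2R)-5-oxooxolane-2-carbonyl chloride | ClC(=O)[C@H]1CCC(=O)O1 | intermediate (not isolated)
3 | (5R)-5-acetyloxolan-2-one | CC(=O)[C@H]1CCC(=O)O1 | intermediate
4 | (5R)-5-(prop-1-en-2-yl)oxolan-2-one | C=C(C)[C@H]1CCC(=O)O1 | intermediate
5 | potassium (4R)-4-hydroxy-5-methylhex-5-enoate | [K+].[O-]C(=O)CC[C@@H](O)C(C)=C | intermediate (not isolated)
6 | triethylsilyl (4R)-5-methyl-4-(triethylsilyloxy)hex-5-enoate | CC[Si](CC)(CC)OC(=O)CC[C@@H](O[Si](CC)(CC)CC)C(C)=C | intermediate (not isolated)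
7 | (4R)-5-methyl-4-(triethylsilyloxy)hex-5-enoic acid | OC(=O)CC[C@@H](O[Si](CC)(CC)CC)C(C)=C | intermediate
8 | (4R)-4-benzyl-1,3-oxazolidin-2-one | O=C1N[C@H](Cc2ccccc2)CO1 | starting material
9 | (4R)-5-methyl-4-(triethylsilyloxy)hex-5-enoic pivalic anhydride | CC(C)(C)C(=O)OC(=O)CC[C@@H](O[Si](CC)(CC)CC)C(C)=C | intermediate (not isolated)
10 | (4R)-4-benzyl-3-[(4R)-5-methyl-4-(triethylsilyloxy)hex-5-enoyl]-1,3-oxazolidin-2-one | O=C(CC[C@@H](O[Si](CC)(CC)CC)C(C)=C)N1[C@H](Cc2ccccc2)COC1=O | intermediate
11 | acrolein (prop-2-enal) | C=CC=O | starting material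
12 | (4R)-4-benzyl-3-[(2R,4R)-2-[(1S)-1-hydroxyprop-2-en-1-yl]-5-methyl-4-(triethylsilyloxy)hex-5-enoyl]-1,3-oxazolidin-2-one | C=C[C@H](O)[C@H](C(=O)N1[C@H](Cc2ccccc2)COC1=O)C[C@@H](O[Si](CC)(CC)CC)C(C)=C | intermediate
13 | (2R,4R)-2-[(1S)-1-hydroxyprop-2-en-1-yl]-N-methoxy-N,5-dimethyl-4-(triethylsilyloxy)hex-5-enamide | C=C[C@H](O)[C@H](C(=O)N(C)OC)C[C@@H](O[Si](CC)(CC)CC)C(C)=C | intermediate
14 | (2R,4R)-2-[(1S)-1-(tert-butyldimethylsilyloxy)prop-2-en-1-yl]-N-methoxy-N,5-dimethyl-4-(triethylsilyloxy)hex-5-enamide | C=C[C@H](O[Si](C)(C)C(C)(C)C)[C@H](C(=O)N(C)OC)C[C@@H](O[Si](CC)(CC)CC)C(C)=C | intermediate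
15 | (2R,4R)-2-[(1R)-1-(tert-butyldimethylsilyloxy)-2-oxoethyl]-N-methoxy-N-methyl-5-oxo-4-(triethylsilyloxy)hexanamide | O=C[C@H](O[Si](C)(C)C(C)(C)C)[C@H](C(=O)N(C)OC)C[C@@H](O[Si](CC)(CC)CC)C(C)=O | intermediate
16 | (1R,2R,4S,5R)-2-(tert-butyldimethylsilyloxy)-4-hydroxy-N-methoxy-N,4-dimethyl-3-oxo-5-(triethylsilyloxy)cyclohexane-1-carboxamide | CON(C)C(=O)[C@@H]1C[C@@H](O[Si](CC)(CC)CC)[C@](C)(O)C(=O)[C@@H]1O[Si](C)(C)C(C)(C)C | intermediate
17 | (1R,2R,3S,4R,5R)-2-(tert-butyldimethylsilyloxy)-3,4-dihydroxy-N-methoxy-N,4-dimethyl-5-(triethylsilyloxy)cyclohexane-1-carboxamide | CON(C)C(=O)[C@@H]1C[C@@H](O[Si](CC)(CC)CC)[C@](C)(O)[C@@H](O)[C@@H]1O[Si](C)(C)C(C)(C)C | intermediate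
18 | (1R,2R,3S,4S,5R)-2,3-bis(tert-butyldimethylsilyloxy)-4-hydroxy-N-methoxy-N,4-dimethyl-5-(triethylsilyloxy)cyclohexane-1-carboxamide | CON(C)C(=O)[C@@H]1C[C@@H](O[Si](CC)(CC)CC)[C@](C)(O)[C@@H](O[Si](C)(C)C(C)(C)C)[C@@H]1O[Si](C)(C)C(C)(C)C | intermediate
19 | (1R,2R,3S,4S,5R)-2,3-bis(tert-butyldimethylsilyloxy)-4,5-dihydroxy-N-methoxy-N,4-dimethylcyclohexane-1-carboxamide | CON(C)C(=O)[C@@H]1C[C@@H](O)[C@](C)(O)[C@@H](O[Si](C)(C)C(C)(C)C)[C@@H]1O[Si](C)(C)C(C)(C)C | intermediate
20 | (1R,2R,3S,4R,5R)-2,3-bis(tert-butyldimethylsilyloxy)-4-hydroxy-5-(methanesulfonyloxy)-N-methoxy-N,4-dimethylcyclohexane-1-carboxamide | CON(C)C(=O)[C@@H]1C[C@@H](OS(C)(=O)=O)[C@](C)(O)[C@@H](O[Si](C)(C)C(C)(C)C)[C@@H]1O[Si](C)(C)C(C)(C)C | intermediate (not isolated)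
21 | (1S,3R,4R,5S,6S)-4,5-bis(tert-butyldimethylsilyloxy)-N-methoxy-N,6-dimethyl-7-oxabicyclo[4.1.0]heptane-3-carboxamide | CON(C)C(=O)[C@@H]1C[C@@H]2O[C@]2(C)[C@@H](O[Si](C)(C)C(C)(C)C)[C@@H]1O[Si](C)(C)C(C)(C)C | intermediate
22 | 1-[(1S,3R,4R,5S,6S)-4,5-bis(tert-butyldimethylsilyloxy)-6-methyl-7-oxabicyclo[4.1.0]heptan-3-yl]ethan-1-one | CC(=O)[C@@H]1C[C@@H]2O[C@]2(C)[C@@H](O[Si](C)(C)C(C)(C)C)[C@@H]1O[Si](C)(C)C(C)(C)C | intermediate
23 | 1-[(1S,3R,4R,5S,6S)-4,5-bis(tert-butyldimethylsilyloxy)-6-methyl-7-oxabicyclo[4.1.0]heptan-3-yl]ethenyl trifluoromethanesulfonate | C=C(OS(=O)(=O)C(F)(F)F)[C@@H]1C[C@@H]2O[C@]2(C)[C@@H](O[Si](C)(C)C(C)(C)C)[C@@H]1O[Si](C)(C)C(C)(C)C | intermediate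
24 | 4-methylpent-3-en-1-ol | CC(C)=CCCO | starting material
25 | 4-methylpent-3-enal | CC(C)=CCC=O | intermediate
26 | (3S)-2-[(1S,3S,4R,5S,6S)-4,5-bis(tert-butyldimethylsilyloxy)-6-methyl-7-oxabicyclo[4.1.0]heptan-3-yl]-6-methylhepta-1,5-dien-3-ol | C=C([C@H](CC=C(C)C)O)[C@@H]1C[C@@H]2O[C@]2(C)[C@@H](O[Si](C)(C)C(C)(C)C)[C@@H]1O[Si](C)(C)C(C)(C)C | intermediate
27 | (3S)-2-[(1S,3S,4R,5S,6S)-4,5-bis(tert-butyldimethylsilyloxy)-6-methyl-7-oxabicyclo[4.1.0]heptan-3-yl]-6-methylhepta-1,5-dien-3-yl acetate | C=C([C@H](CC=C(C)C)OC(C)=O)[C@@H]1C[C@@H]2O[C@]2(C)[C@@H](O[Si](C)(C)C(C)(C)C)[C@@H]1O[Si](C)(C)C(C)(C)C | intermediate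
28 | (3S)-2-[(1S,3S,4R,5S,6R)-4,5-dihydroxy-6-methyl-7-oxabicyclo[4.1.0]heptan-3-yl]-6-methylhepta-1,5-dien-3-yl acetate | C=C([C@H](CC=C(C)C)OC(C)=O)[C@@H]1C[C@@H]2O[C@]2(C)[C@@H](O)[C@@H]1O | intermediate
29 | angelic acid, (2Z)-2-methylbut-2-enoic acid | C/C=C(/C)C(=O)O | starting material
30 | (2Z)-2-methylbut-2-enoic 2,4,6-trichlorobenzoic anhydride | C/C=C(/C)C(=O)OC(=O)c1c(Cl)cc(Cl)cc1Cl | intermediate (not isolated)
31 | (1S,2S,3R,4S,6S)-4-[(3S)-3-acetoxy-6-methylhepta-1,5-dien-2-yl]-1-methyl-7-oxabicyclo[4.1.0]heptane-2,3-diyl bis[(2Z)-2-methylbut-2-enoate] | C=C([C@H](CC=C(C)C)OC(C)=O)[C@@H]1C[C@@H]2O[C@]2(C)[C@@H](OC(=O)/C(C)=C\C)[C@@H]1OC(=O)/C(C)=C\C | target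

## Step count and least certain steps

Total: 20 steps. Longest linear sequence: 19 steps (steps 1–15 and 17–20, from 1 to 31); the aldehyde branch (step 16) is one step.

**Step 9 (key step).** The most likely failures are attack on the wrong face of the ketone (the C4 epimer cannot close the oxirane), enolisation of the α-silyloxy aldehyde with loss of configuration at C6, and a base-mediated aldol reaction from C3 onto the aldehyde that closes a five-membered ring instead. Fallback: starting from 15, a ketyl–carbonyl (pinacol) cyclisation with SmI2 and t-BuOH in THF at −78 °C forms the same C4–C5 bond. The new oxygen at C4 is expected anti to the adjacent C3 silyloxy group, giving the cis-4,5-diol (1R,2R,3R,4R,5R)-2-(tert-butyldimethylsilyloxy)-3,4-dihydroxy-N-methoxy-N,4-dimethyl-5-(triethylsilyloxy)cyclohexane-1-carboxamide F1. Parikh–Doering oxidation (SO3·pyridine, DMSO, iPr2NEt) of its secondary hydroxyl erases the C5 centre and returns to the route at 16.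

**Step 10.** The risk is poor facial selectivity if ligand exchange at the hindered tertiary hydroxyl is slow and hydride arrives externally. Fallback: starting from 16, the C4 hydroxyl is silylated with chlorodimethylsilane and imidazole to the hydridosilyl ether (1R,2R,4S,5R)-2-(tert-butyldimethylsilyloxy)-4-(dimethylsilyloxy)-N-methoxy-N,4-dimethyl-3-oxo-5-(triethylsilyloxy)cyclohexane-1-carboxamide F2. Tethered intramolecular hydrosilylation (catalytic fluoride at −78 °C) must deliver hydride from the O4 face and gives the cyclic dimethylsilylene derivative of the trans-diol F3. Its methanolysis (K2CO3, MeOH) returns to the route at 17.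

**Step 17.** The risks are low selectivity at C8 if the ligand-controlled addition is mismatched with the adjacent C1 centre, slow nickel insertion into the hindered triflate, and isomerisation or self-condensation of aldehyde 25. Fallback: starting from 23 and 25, the ligand-free NiCl2/CrCl2 coupling in DMF gives 26 together with its C8 epimer, the (3R)-alcohol F4. Buffered Dess–Martin oxidation of the mixture gives the enone 2-[(1S,3S,4R,5S,6S)-4,5-bis(tert-butyldimethylsilyloxy)-6-methyl-7-oxabicyclo[4.1.0]heptan-3-yl]-6-methylhepta-1,5-dien-3-one F5. Corey–Bakshi–Shibata reduction with the (R)-oxazaborolidine and catecholborane then sets 8S by ketone reduction, no longer in the C–C bond formation, and returns to the route at 26.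

**Step 20.** The risks are incomplete acylation of the hindered C5 hydroxyl next to the quaternary oxirane carbon, and Z→E isomerisation of the angelate during prolonged heating. Fallback: starting from 28, both hydroxyls are acylated with 2-[bis(2,2,2-trifluoroethoxy)phosphoryl]propanoic acid (DCC, DMAP) to the bis(phosphonopropanoate) F6. A double Still–Gennari olefination with acetaldehyde (KN(SiMe3)2, 18-crown-6, THF, −78 °C) then builds both (Z)-2-methylbut-2-enoates on the ester and returns to the route at 31.

## Further compounds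

F1 | step 9 | (1R,2R,3R,4R,5R)-2-(tert-butyldimethylsilyloxy)-3,4-dihydroxy-N-methoxy-N,4-dimethyl-5-(triethylsilyloxy)cyclohexane-1-carboxamide | CON(C)C(=O)[C@@H]1C[C@@H](O[Si](CC)(CC)CC)[C@](C)(O)[C@H](O)[C@@H]1O[Si](C)(C)C(C)(C)C
F2 | step 10 | (1R,2R,4S,5R)-2-(tert-butyldimethylsilyloxy)-4-(dimethylsilyloxy)-N-methoxy-N,4-dimethyl-3-oxo-5-(triethylsilyloxy)cyclohexane-1-carboxamide | CON(C)C(=O)[C@@H]1C[C@@H](O[Si](CC)(CC)CC)[C@](C)(O[SiH](C)C)C(=O)[C@@H]1O[Si](C)(C)C(C)(C)C
F3 | step 10 | cyclic dimethylsilylene derivative of 17 across O4 and O5 (trans-fused 2,2-dimethyl-1,3,2-dioxasilolane) | CON(C)C(=O)[C@@H]1C[C@@H](O[Si](CC)(CC)CC)[C@]2(C)O[Si](C)(C)O[C@H]2[C@@H]1O[Si](C)(C)C(C)(C)C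
F4 | step 17 | (3R)-2-[(1S,3S,4R,5S,6S)-4,5-bis(tert-butyldimethylsilyloxy)-6-methyl-7-oxabicyclo[4.1.0]heptan-3-yl]-6-methylhepta-1,5-dien-3-ol | C=C([C@@H](CC=C(C)C)O)[C@@H]1C[C@@H]2O[C@]2(C)[C@@H](O[Si](C)(C)C(C)(C)C)[C@@H]1O[Si](C)(C)C(C)(C)C
F5 | step 17 | 2-[(1S,3S,4R,5S,6S)-4,5-bis(tert-butyldimethylsilyloxy)-6-methyl-7-oxabicyclo[4.1.0]heptan-3-yl]-6-methylhepta-1,5-dien-3-one | C=C(C(=O)CC=C(C)C)[C@@H]1C[C@@H]2O[C@]2(C)[C@@H](O[Si](C)(C)C(C)(C)C)[C@@H]1O[Si](C)(C)C(C)(C)C
F6 | step 20 | bis{2-[bis(2,2,2-trifluoroethoxy)phosphoryl]propanoate} of diol 28 (epimeric at the two phosphonate-bearing carbons) | C=C([C@H](CC=C(C)C)OC(C)=O)[C@@H]1C[C@@H]2O[C@]2(C)[C@@H](OC(=O)C(C)P(=O)(OCC(F)(F)F)OCC(F)(F)F)[C@@H]1OC(=O)C(C)P(=O)(OCC(F)(F)F)OCC(F)(F)F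
A1 | alternative 1 | (2S,3S,4S,5S)-4,5-dihydroxy-2,3-bis[(4-methoxybenzyl)oxy]-4-methylcyclohexan-1-one | O=C1C[C@H](O)[C@](C)(O)[C@@H](OCc2ccc(OC)cc2)[C@@H]1OCc2ccc(OC)cc2
A2 | alternative 1 | (2S,3R,4S,5S)-2-methoxy-4,5-bis[(4-methoxybenzyl)oxy]-3-methyl-6-methylideneoxan-3-ol | C=C1O[C@H](OC)[C@](C)(O)[C@@H](OCc2ccc(OC)cc2)[C@@H]1OCc2ccc(OC)cc2
A3 | alternative 2 | 5-iodo-1-methyl-7,8-bis(tert-butyldimethylsilyloxy)-2-oxabicyclo[2.2.2]octan-3-one (stereoisomer of the SMILES) | O=C1O[C@@]2(C)[C@H](I)C[C@@H]1[C@@H](O[Si](C)(C)C(C)(C)C)[C@@H]2O[Si](C)(C)C(C)(C)C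
A4 | alternative 2 | (1R,5R,6R)-5,6-bis(tert-butyldimethylsilyloxy)-4-methylcyclohex-3-ene-1-carboxylic acid | OC(=O)[C@@H]1CC=C(C)[C@@H](O[Si](C)(C)C(C)(C)C)[C@@H]1O[Si](C)(C)C(C)(C)C
A5 | alternative 3 | cis-fused epoxy α-methylene-γ-butyrolactone with the C5 4-methoxybenzyl ether (stereoisomer of the SMILES) | C=C1C(=O)O[C@@H]2[C@H]1C[C@@H]3O[C@]3(C)[C@H]2OCc4ccc(OC)cc4
A6 | alternative 3 | methyl (2Z)-2-(bromomethyl)-4-{3-[1-(4-methoxybenzyloxy)-2-oxoethyl]-3-methyloxiran-2-yl}but-2-enoate (stereoisomer of the SMILES) | BrC/C(C(=O)OC)=C\C[C@@H]1O[C@]1(C)[C@@H](OCc2ccc(OC)cc2)C=O
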